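**Plan**
- Retrosynthesis: the diene is cut at C13=C14 (phosphonate olefination) and the chain at C8–C9 (alkyne–bromoalkyne coupling), leaving a C6‑ethynyl peroxylactone. Its lactone O–C4 bond is traced back to a formyl group on C4 (Baeyer–Villiger).
- Enabling feature: in the 1,2‑dioxane ring (O1, O2, C3, C4, C5, C6) the ring‑fusion bond C3–C4 joins an acetal‑level carbon (C3: H, peroxide O, CH2CO arm) to the quaternary C4. C3 can therefore be a peroxycarbenium ion and C4 the carbon end of an aldehyde silyl enol ether.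
- Forward order: C4–C5 by enolate alkylation of a 2‑methylglycidyl triflate, C6–OO by epoxide perhydrolysis, C7 to ethynyl, O–C3 by peroxyacetal exchange. Then the dioxane ring (C3–C4), then the lactone ring, then the C9–C16 chain.
- Stereochemistry: C6 comes from (S)‑2‑methylglycidol, with inversion in the perhydrolysis. C3 and C4 are set relative to C6 in the chair‑like ring closure. The Baeyer–Villiger step retains C4, and the olefination sets the new alkene E.

Key step: step 10

Assumption: (S)‑2‑methylglycidol is bought as the single enantiomer; C4 (compounds 4–14) and the acetal carbon (13–15) are carried as epimer mixtures and left undefined in the SMILES because both are planarised in or before step 10, and 15 is drawn as its expected major E isomer.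

**Route**

Step 1
Reactants: 1 (S)-2-methylglycidol
Product: 2 [(2R)-2-methyloxiran-2-yl]methyl trifluoromethanesulfonate
Conditions: Tf2O, 2,6-lutidine, CH2Cl2, −78 °C
Reagents that add atoms: trifluoromethanesulfonic anhydride, O=S(=O)(OS(=O)(=O)C(F)(F)F)C(F)(F)F
Why: Sulfonylation of a primary alcohol: triflic anhydride with a hindered pyridine base at low temperature converts the hydroxyl into the triflate without touching the epoxide or the quaternary stereocentre, and the cold solution is used at once.

Step 2
Reactants: 2 [(2R)-2-methyloxiran-2-yl]methyl trifluoromethanesulfonate; 3 methyl propanoate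
Product: 4 methyl 2-methyl-3-[(2S)-2-methyloxiran-2-yl]propanoate
Conditions: LDA, THF, −78 °C; then 2, −78 → −40 °C
Reagents that add atoms: none
Why: Ester enolate alkylation (SN2): the lithium enolate displaces the primary triflate far faster than it can open the epoxide, so C4–C5 forms by direct substitution with the epoxide stereocentre (future C6) unchanged, while C4 forms as both epimers, which is of no consequence.

Step 3
Reactants: 4 methyl 2-methyl-3-[(2S)-2-methyloxiran-2-yl]propanoate
Product: 6 (2S)-2-methyl-2-(2-methylbut-3-en-1-yl)oxirane, via 2-methyl-3-[(2S)-2-methyloxiran-2-yl]propanal 5 (not isolated)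
Conditions: DIBAL-H, CH2Cl2, −78 °C; then Ph3P=CH2 (from Ph3PCH3Br, KHMDS), THF, −78 °C → rt
Reagents that add atoms: methyltriphenylphosphonium bromide (as its ylide), C[P+](c1ccccc1)(c1ccccc1)c1ccccc1.[Br-]
Why: Partial ester reduction followed by Wittig methylenation in one flask: the aluminium hemiacetal formed at −78 °C releases the aldehyde only as the ylide consumes it, which avoids isolating the volatile epoxy aldehyde and masks the future C4 formyl group as a vinyl group that is inert to the acidic and oxidising steps ahead.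

Step 4
Reactants: 6 (2S)-2-methyl-2-(2-methylbut-3-en-1-yl)oxirane
Product: 7 (2R)-2-hydroperoxy-2,4-dimethylhex-5-en-1-ol
Conditions: anhydrous H2O2 in Et2O, phosphomolybdic acid (cat.), 0 °C → rt
Reagents that add atoms: hydrogen peroxide, OO
Why: Acid-catalysed epoxide perhydrolysis: under Mo(VI) heteropolyacid catalysis hydrogen peroxide attacks the activated 2,2-disubstituted epoxide at its tertiary carbon from the rear (borderline SN2), so the C6–OO bond forms with inversion and fixes the peroxide-bearing stereocentre, the primary C–O bond staying intact.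

Step 5
Reactants: 7 (2R)-2-hydroperoxy-2,4-dimethylhex-5-en-1-ol
Product: 8 (2R)-2-[(2-methoxypropan-2-yl)peroxy]-2,4-dimethylhex-5-en-1-ol
Conditions: 2-methoxypropene, PPTS (cat.), CH2Cl2, −40 °C; Et3N quench
Reagents that add atoms: 2-methoxypropene, COC(C)=C
Why: Peroxyketalisation by acid-catalysed addition to an enol ether: the hydroperoxy group, an alpha-effect nucleophile with its reacting oxygen one atom away from the quaternary carbon, should be ketalised under kinetic control ahead of the neopentyl-type hydroxyl, and the cold amine quench stops acid-catalysed closure to a 1,2,4-trioxane.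

Step 6
Reactants: 8 (2R)-2-[(2-methoxypropan-2-yl)peroxy]-2,4-dimethylhex-5-en-1-ol
Product: 10 (5R)-5-[(2-methoxypropan-2-yl)peroxy]-3,5-dimethylhept-1-en-6-yne, via (2R)-2-[(2-methoxypropan-2-yl)peroxy]-2,4-dimethylhex-5-enal 9 (not isolated)
Conditions: Dess–Martin periodinane, NaHCO3, CH2Cl2, 0 °C → rt; then dimethyl (1-diazo-2-oxopropyl)phosphonate, K2CO3, MeOH, 0 °C → rt
Reagents that add atoms: dimethyl (1-diazo-2-oxopropyl)phosphonate, CC(=O)C(=[N+]=[N-])P(=O)(OC)OC
Why: Dess–Martin oxidation followed by Ohira–Bestmann (Seyferth–Gilbert) homologation: the alpha-peroxy aldehyde has no alpha hydrogen and the peroxyketal carries no hydrogen on either peroxide-bearing carbon, so neither epimerisation nor base-induced peroxide fragmentation of the Kornblum–DeLaMare type is open while the diazophosphonate anion turns CHO into C≡CH.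

Step 7
Reactants: 10 (5R)-5-[(2-methoxypropan-2-yl)peroxy]-3,5-dimethylhept-1-en-6-yne; 11 methyl 3,3-dimethoxypropanoate
Product: 13 methyl 3-{[(3R)-3,5-dimethylhept-6-en-1-yn-3-yl]peroxy}-3-methoxypropanoate, via (5R)-5-hydroperoxy-3,5-dimethylhept-1-en-6-yne 12 (not isolated)
Conditions: CSA (cat.), MeOH, rt; evaporate; then 11 (excess), 5 Å MS, CH2Cl2, rt
Reagents that add atoms: none
Why: Acid-catalysed peroxyketal methanolysis followed by transacetalisation: the liberated tertiary hydroperoxide exchanges one methoxy group of the dimethyl acetal under the same sulfonic acid, the equilibrium being drawn forward by excess acetal and by sequestering methanol, and the new acetal carbon (future C3) forms as both epimers, which is irrelevant.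

Step 8
Reactants: 13 methyl 3-{[(3R)-3,5-dimethylhept-6-en-1-yn-3-yl]peroxy}-3-methoxypropanoate
Product: 14 methyl 3-{[(3R)-3,5-dimethyl-6-oxohex-1-yn-3-yl]peroxy}-3-methoxypropanoate
Conditions: O3, CH2Cl2/MeOH, NaHCO3, Sudan Red 7B, −78 °C; then Me2S, −78 °C → rt
Reagents that add atoms: ozone, [O-][O+]=O
Why: Chemoselective ozonolysis with reductive work-up: the monosubstituted alkene reacts with ozone far faster than the terminal alkyne, the dye marks the end point, and dimethyl sulfide reduces the ozonolysis peroxides but not the dialkyl peroxyacetal, so the C4 aldehyde is unmasked only now, after the hydroperoxide has been capped.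

Step 9
Reactants: 14 methyl 3-{[(3R)-3,5-dimethyl-6-oxohex-1-yn-3-yl]peroxy}-3-methoxypropanoate
Product: 15 methyl 3-{[(3R,5E)-6-[(tert-butyldimethylsilyl)oxy]-3,5-dimethylhex-5-en-1-yn-3-yl]peroxy}-3-methoxypropanoate
Conditions: TBSOTf, Et3N, CH2Cl2, −78 → 0 °C
Reagents that add atoms: tert-butyldimethylsilyl trifluoromethanesulfonate, CC(C)(C)[Si](C)(C)OS(=O)(=O)C(F)(F)F
Why: Soft enolisation and O-silylation of an alpha-branched aldehyde: silyl triflate with excess triethylamine at low temperature gives the trisubstituted silyl enol ether, the amine keeping the medium basic so that the peroxyacetal is not ionised, and the E isomer (silyloxy group cis to methyl) should predominate for steric reasons.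

Step 10
Reactants: 15 methyl 3-{[(3R,5E)-6-[(tert-butyldimethylsilyl)oxy]-3,5-dimethylhex-5-en-1-yn-3-yl]peroxy}-3-methoxypropanoate
Product: 16 methyl 2-[(3R,4R,6R)-6-ethynyl-4-formyl-4,6-dimethyl-1,2-dioxan-3-yl]acetate
Conditions: TBSOTf (cat.), 2,6-di-tert-butyl-4-methylpyridine, CH2Cl2 (0.01 M), −78 → −20 °C; Et3N quench
Reagents that add atoms: none
Why: Proposed new method: TBSOTf silylates the methoxy oxygen of the peroxyacetal and expels TBSOMe to give the E-configured secondary peroxycarbenium ion at C3, which the tethered silyl enol ether attacks through C4; the resulting silyloxocarbenium ion returns its silyl group to triflate, so the aldehyde is released and the promoter turns over. The closest known reaction type is the intermolecular Lewis-acid-mediated (Mukaiyama-type) addition of silyl enol ethers to peroxycarbenium ions generated from peroxyacetals, together with oxocarbenium ring closures to tetrahydropyrans. The 1,2-dioxane (C3, C4, C5, C6, O, O) closes in a 6-(enolexo)-endo-trig mode through a chair in which the C=O+ bond lies inside the forming ring and the enol C=C outside it. C3 is set by the CH2CO2Me arm of the E-peroxycarbenium ion taking the equatorial site, and C4 by the enol ether face that places the slim sp2 silyloxymethylidene carbon pseudo-axial (cis to the C3 arm) and the methyl group equatorial; both are tied to C6 because the ethynyl group (A value about 0.4) rather than the methyl group (about 1.7) takes the axial position there. The step needs ionisation by loss of methoxide and not of the peroxide, which the hard silicon electrophile binding the more basic methoxy oxygen should secure, and ring closure ahead of oligomerisation or protodesilylation, which high dilution, low temperature and the hindered pyridine base should secure.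

Step 11
Reactants: 16 methyl 2-[(3R,4R,6R)-6-ethynyl-4-formyl-4,6-dimethyl-1,2-dioxan-3-yl]acetate
Product: 17 methyl 2-[(3R,4R,6R)-6-ethynyl-4-(formyloxy)-4,6-dimethyl-1,2-dioxan-3-yl]acetate
Conditions: mCPBA, Na2HPO4, CH2Cl2, 0 °C → rt
Reagents that add atoms: 3-chloroperoxybenzoic acid, OOC(=O)c1cccc(Cl)c1
Why: Baeyer–Villiger oxidation of an alpha-quaternary aldehyde: in the Criegee adduct the tertiary C4 migrates in preference to hydrogen and does so with retention, so the lactone oxygen arrives on C4 on the face that the formyl carbon occupied, cis to the C3 arm, while alkyne, ester and dialkyl peroxide are inert to the buffered peracid.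

Step 12
Reactants: 17 methyl 2-[(3R,4R,6R)-6-ethynyl-4-(formyloxy)-4,6-dimethyl-1,2-dioxan-3-yl]acetate
Product: 19 (3R,4aR,7aR)-3-ethynyl-3,4a-dimethyltetrahydro-3H-furo[3,2-c][1,2]dioxin-6(4H)-one, via methyl 2-[(3R,4R,6R)-6-ethynyl-4-hydroxy-4,6-dimethyl-1,2-dioxan-3-yl]acetate 18 (not isolated)
Conditions: TsOH·H2O (cat.), MeOH, rt; then toluene, 40 °C
Reagents that add atoms: none
Why: Acid-catalysed transesterification followed by lactonisation: methanol removes the formyl group and the tertiary alcohol, held cis to the CH2CO2Me arm on the dioxane, closes the five-membered lactone by 5-exo-trig acyl substitution under conditions that cannot trigger base-induced loss of the peroxide from C3.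

Step 13
Reactants: 20 pent-4-yn-1-ol
Product: 21 5-bromopent-4-yn-1-ol
Conditions: NBS, AgNO3 (cat.), acetone, rt
Reagents that add atoms: N-bromosuccinimide, O=C1CCC(=O)N1Br
Why: Silver-catalysed electrophilic bromination of a terminal alkyne with N-bromosuccinimide gives the 1-bromoalkyne needed as the electrophilic coupling partner, the free hydroxyl being tolerated.

Step 14
Reactants: 19 (3R,4aR,7aR)-3-ethynyl-3,4a-dimethyltetrahydro-3H-furo[3,2-c][1,2]dioxin-6(4H)-one; 21 5-bromopent-4-yn-1-ol
Product: 22 (3R,4aR,7aR)-3-(7-hydroxyhepta-1,3-diyn-1-yl)-3,4a-dimethyltetrahydro-3H-furo[3,2-c][1,2]dioxin-6(4H)-one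
Conditions: CuCl (cat.), NH2OH·HCl, n-BuNH2, MeOH/THF, 0 °C
Reagents that add atoms: none
Why: Cadiot–Chodkiewicz coupling: the copper(I) acetylide of 19 couples with the 1-bromoalkyne to form the C8–C9 sp–sp bond, hydroxylamine keeping copper in the +1 state, and the brief exposure to amine at 0 °C should leave the lactone and the dialkyl peroxide intact.

Step 15
Reactants: 22 (3R,4aR,7aR)-3-(7-hydroxyhepta-1,3-diyn-1-yl)-3,4a-dimethyltetrahydro-3H-furo[3,2-c][1,2]dioxin-6(4H)-one
Product: 23 (3S,4aR,7aR)-3-(7-hydroxyheptyl)-3,4a-dimethyltetrahydro-3H-furo[3,2-c][1,2]dioxin-6(4H)-one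
Conditions: KO2CN=NCO2K, AcOH, MeOH/pyridine, 0 °C → rt (repeated charges)
Reagents that add atoms: none
Why: Diimide reduction: diazene generated in situ from potassium azodicarboxylate and acetic acid transfers H2 to carbon–carbon multiple bonds in a concerted way and does not reduce O–O bonds or cleave the propargylic C6–O bond, so repeated charges should saturate the diyne to the C7–C13 chain.

Step 16
Reactants: 23 (3S,4aR,7aR)-3-(7-hydroxyheptyl)-3,4a-dimethyltetrahydro-3H-furo[3,2-c][1,2]dioxin-6(4H)-one
Product: 24 7-[(3S,4aR,7aR)-3,4a-dimethyl-6-oxotetrahydro-3H-furo[3,2-c][1,2]dioxin-3-yl]heptanal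
Conditions: Dess–Martin periodinane, NaHCO3, CH2Cl2, 0 °C → rt
Reagents that add atoms: none
Why: Dess–Martin oxidation converts the primary alcohol into the aldehyde under buffered, non-basic conditions that the peroxide and the lactone tolerate.

Step 17
Reactants: 24 7-[(3S,4aR,7aR)-3,4a-dimethyl-6-oxotetrahydro-3H-furo[3,2-c][1,2]dioxin-3-yl]heptanal; 25 diethyl [(2E)-3-phenylprop-2-en-1-yl]phosphonate
Product: 26 plakortolide Q
Conditions: LiHMDS, THF, −78 °C; then 24, −78 → 0 °C
Reagents that add atoms: none
Why: Horner–Wadsworth–Emmons olefination with an allylic phosphonate: the lithiated cinnamylphosphonate adds through its alpha carbon and the adduct collapses to the more stable E alkene at C13=C14, the styryl double bond keeping its E geometry, and the preformed stabilised anion at −78 °C should not deprotonate the lactone.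

**Compound list**
1 | (S)-2-methylglycidol | C[C@]1(CO)CO1 | starting material
2 | [(2R)-2-methyloxiran-2-yl]methyl trifluoromethanesulfonate | C[C@]1(COS(=O)(=O)C(F)(F)F)CO1 | intermediate
3 | methyl propanoate | CCC(=O)OC | starting material
4 | methyl 2-methyl-3-[(2S)-2-methyloxiran-2-yl]propanoate (C2 epimers) | C[C@]1(CC(C)C(=O)OC)CO1 | intermediate
5 | 2-methyl-3-[(2S)-2-methyloxiran-2-yl]propanal (C2 epimers) | C[C@]1(CC(C)C=O)CO1 | intermediate
6 | (2S)-2-methyl-2-(2-methylbut-3-en-1-yl)oxirane | C[C@]1(CC(C)C=C)CO1 | intermediate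
7 | (2R)-2-hydroperoxy-2,4-dimethylhex-5-en-1-ol | C[C@@](OO)(CC(C)C=C)CO | intermediate
8 | (2R)-2-[(2-methoxypropan-2-yl)peroxy]-2,4-dimethylhex-5-en-1-ol | C[C@@](OOC(C)(C)OC)(CC(C)C=C)CO | intermediate
9 | (2R)-2-[(2-methoxypropan-2-yl)peroxy]-2,4-dimethylhex-5-enal | C[C@@](OOC(C)(C)OC)(CC(C)C=C)C=O | intermediate
10 | (5R)-5-[(2-methoxypropan-2-yl)peroxy]-3,5-dimethylhept-1-en-6-yne | C[C@@](OOC(C)(C)OC)(CC(C)C=C)C#C | intermediate
11 | methyl 3,3-dimethoxypropanoate | COC(CC(=O)OC)OC | starting material
12 | (5R)-5-hydroperoxy-3,5-dimethylhept-1-en-6-yne | C[C@@](OO)(CC(C)C=C)C#C | intermediate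
13 | methyl 3-{[(3R)-3,5-dimethylhept-6-en-1-yn-3-yl]peroxy}-3-methoxypropanoate | C[C@@](OOC(OC)CC(=O)OC)(CC(C)C=C)C#C | intermediate
14 | methyl 3-{[(3R)-3,5-dimethyl-6-oxohex-1-yn-3-yl]peroxy}-3-methoxypropanoate | C[C@@](OOC(OC)CC(=O)OC)(CC(C)C=O)C#C | intermediate
15 | methyl 3-{[(3R,5E)-6-[(tert-butyldimethylsilyl)oxy]-3,5-dimethylhex-5-en-1-yn-3-yl]peroxy}-3-methoxypropanoate | COC(CC(=O)OC)OO[C@@](C)(C#C)C/C(C)=C/O[Si](C)(C)C(C)(C)C | intermediate
16 | methyl 2-[(3R,4R,6R)-6-ethynyl-4-formyl-4,6-dimethyl-1,2-dioxan-3-yl]acetate | C[C@]1(C#C)C[C@@](C)(C=O)[C@@H](CC(=O)OC)OO1 | intermediate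
17 | methyl 2-[(3R,4R,6R)-6-ethynyl-4-(formyloxy)-4,6-dimethyl-1,2-dioxan-3-yl]acetate | C[C@]1(C#C)C[C@@](C)(OC=O)[C@@H](CC(=O)OC)OO1 | intermediate
18 | methyl 2-[(3R,4R,6R)-6-ethynyl-4-hydroxy-4,6-dimethyl-1,2-dioxan-3-yl]acetate | C[C@]1(C#C)C[C@@](C)(O)[C@@H](CC(=O)OC)OO1 | intermediate
19 | (3R,4aR,7aR)-3-ethynyl-3,4a-dimethyltetrahydro-3H-furo[3,2-c][1,2]dioxin-6(4H)-one (cis-fused peroxylactone) | C[C@]1(C#C)C[C@@]2(C)OC(=O)C[C@H]2OO1 | intermediate
20 | pent-4-yn-1-ol | C#CCCCO | starting material
21 | 5-bromopent-4-yn-1-ol | OCCCC#CBr | intermediate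
22 | (3R,4aR,7aR)-3-(7-hydroxyhepta-1,3-diyn-1-yl)-3,4a-dimethyltetrahydro-3H-furo[3,2-c][1,2]dioxin-6(4H)-one | C[C@]1(C#CC#CCCCO)C[C@@]2(C)OC(=O)C[C@H]2OO1 | intermediate
23 | (3S,4aR,7aR)-3-(7-hydroxyheptyl)-3,4a-dimethyltetrahydro-3H-furo[3,2-c][1,2]dioxin-6(4H)-one | C[C@]1(CCCCCCCO)C[C@@]2(C)OC(=O)C[C@H]2OO1 | intermediate
24 | 7-[(3S,4aR,7aR)-3,4a-dimethyl-6-oxotetrahydro-3H-furo[3,2-c][1,2]dioxin-3-yl]heptanal | C[C@]1(CCCCCCC=O)C[C@@]2(C)OC(=O)C[C@H]2OO1 | intermediate
25 | diethyl [(2E)-3-phenylprop-2-en-1-yl]phosphonate | CCOP(=O)(C/C=C/c1ccccc1)OCC | starting material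
26 | plakortolide Q, (3S,4aR,7aR)-3,4a-dimethyl-3-[(7E,9E)-10-phenyldeca-7,9-dien-1-yl]tetrahydro-3H-furo[3,2-c][1,2]dioxin-6(4H)-one | C[C@]1(CCCCCC/C=C/C=C/c2ccccc2)C[C@@]2(C)OC(=O)C[C@H]2OO1 | target

**Step count**
Total: 17 steps. Longest linear sequence: 16 steps (steps 1–12 and 14–17, from 1); step 13 is a one-step side branch.

**Steps most likely to fail**

Step 10 (proposed new method). The ester-deactivated peroxyacetal may ionise the wrong way (loss of the peroxide instead of methoxide) or the carbenium ion may lose a proton from C2. The chair preference may also fail to translate into facial selectivity at C4. The fallback uses only known reactions, sets out from 10 and returns at 19, but gives up control of C4.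
- Ozonolysis of the vinyl group of 10 (O3; Me2S) should give (4R)-4-[(2-methoxypropan-2-yl)peroxy]-2,4-dimethylhex-5-ynal F1.
- Silylation (TBSOTf, Et3N) should give the silyl enol ether tert-butyl{[(1E,4R)-4-[(2-methoxypropan-2-yl)peroxy]-2,4-dimethylhex-1-en-5-yn-1-yl]oxy}dimethylsilane F2.
- Rubottom oxidation (mCPBA, NaHCO3) should give (4R)-2-[(tert-butyldimethylsilyl)oxy]-4-[(2-methoxypropan-2-yl)peroxy]-2,4-dimethylhex-5-ynal F3 as both C2 epimers.
- Still–Gennari olefination (methyl bis(2,2,2-trifluoroethyl)phosphonoacetate, KHMDS, 18-crown-6) should give methyl (2Z,6R)-4-[(tert-butyldimethylsilyl)oxy]-6-[(2-methoxypropan-2-yl)peroxy]-4,6-dimethyloct-2-en-7-ynoate F4.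
- Desilylation (HF·pyridine or TBAF) lets the tertiary alcohol close onto the Z ester to give the butenolide 5-{(2R)-2-[(2-methoxypropan-2-yl)peroxy]-2-methylbut-3-yn-1-yl}-5-methylfuran-2(5H)-one F5.
- Acid methanolysis (PPTS, MeOH) frees 5-[(2R)-2-hydroperoxy-2-methylbut-3-yn-1-yl]-5-methylfuran-2(5H)-one F6.
- Amine-catalysed intramolecular oxa-Michael addition (Et2NH, CF3CH2OH) should close the dioxane, necessarily cis-fused, to give 19 together with its diastereomer (3R,4aS,7aS)-3-ethynyl-3,4a-dimethyltetrahydro-3H-furo[3,2-c][1,2]dioxin-6(4H)-one F7, which would have to be separated by chromatography.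

Step 6. Methoxide may add to the alpha-peroxy aldehyde, and the hemiacetal anion may fragment with C–C and O–O cleavage before homologation occurs. The fallback sets out from 9 and returns at 10 by a phosphorus-ylide route that uses no alkoxide. Stork–Zhao olefination (Ph3P=CHI from iodomethyltriphenylphosphonium iodide and NaHMDS, THF, −78 °C) should give (1Z,3R)-1-iodo-3-[(2-methoxypropan-2-yl)peroxy]-3,5-dimethylhepta-1,6-diene F8. Anti elimination of HI with NaHMDS at −78 °C, which the hydrogen-free peroxyketal tolerates, then gives 10.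

Step 14. Copper(I) with a primary amine may cleave the O–O bond or open the lactone, and the bromoalkyne may homocouple. The fallback sets out from 20 and 19 and returns at 23, replacing the copper-only sp–sp coupling by a palladium-catalysed sp–sp2 coupling. Hydrozirconation–iodination of 20 (Cp2Zr(H)Cl, then I2) should give (4E)-5-iodopent-4-en-1-ol F9. Sonogashira coupling with 19 (Pd(PPh3)2Cl2, CuI, Et3N, THF, rt) should give (3R,4aR,7aR)-3-[(3E)-7-hydroxyhept-3-en-1-yn-1-yl]-3,4a-dimethyltetrahydro-3H-furo[3,2-c][1,2]dioxin-6(4H)-one F10. Diimide reduction as in step 15 then gives 23.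

Further compounds
F1 | step 10 | (4R)-4-[(2-methoxypropan-2-yl)peroxy]-2,4-dimethylhex-5-ynal | C[C@@](OOC(C)(C)OC)(CC(C)C=O)C#C
F2 | step 10 | tert-butyl{[(1E,4R)-4-[(2-methoxypropan-2-yl)peroxy]-2,4-dimethylhex-1-en-5-yn-1-yl]oxy}dimethylsilane | C[C@@](OOC(C)(C)OC)(C/C(C)=C/O[Si](C)(C)C(C)(C)C)C#C
F3 | step 10 | (4R)-2-[(tert-butyldimethylsilyl)oxy]-4-[(2-methoxypropan-2-yl)peroxy]-2,4-dimethylhex-5-ynal | C[C@@](OOC(C)(C)OC)(CC(C)(O[Si](C)(C)C(C)(C)C)C=O)C#C
F4 | step 10 | methyl (2Z,6R)-4-[(tert-butyldimethylsilyl)oxy]-6-[(2-methoxypropan-2-yl)peroxy]-4,6-dimethyloct-2-en-7-ynoate | C[C@@](OOC(C)(C)OC)(CC(C)(O[Si](C)(C)C(C)(C)C)/C=C\C(=O)OC)C#C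
F5 | step 10 | 5-{(2R)-2-[(2-methoxypropan-2-yl)peroxy]-2-methylbut-3-yn-1-yl}-5-methylfuran-2(5H)-one | C[C@@](OOC(C)(C)OC)(CC1(C)OC(=O)C=C1)C#C
F6 | step 10 | 5-[(2R)-2-hydroperoxy-2-methylbut-3-yn-1-yl]-5-methylfuran-2(5H)-one | C[C@@](OO)(CC1(C)OC(=O)C=C1)C#C
F7 | step 10 | (3R,4aS,7aS)-3-ethynyl-3,4a-dimethyltetrahydro-3H-furo[3,2-c][1,2]dioxin-6(4H)-one | C[C@]1(C#C)C[C@]2(C)OC(=O)C[C@@H]2OO1
F8 | step 6 | (1Z,3R)-1-iodo-3-[(2-methoxypropan-2-yl)peroxy]-3,5-dimethylhepta-1,6-diene | C[C@@](OOC(C)(C)OC)(CC(C)C=C)/C=C\I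
F9 | step 14 | (4E)-5-iodopent-4-en-1-ol | OCCC/C=C/I
F10 | step 14 | (3R,4aR,7aR)-3-[(3E)-7-hydroxyhept-3-en-1-yn-1-yl]-3,4a-dimethyltetrahydro-3H-furo[3,2-c][1,2]dioxin-6(4H)-one | C[C@]1(C#C/C=C/CCCO)C[C@@]2(C)OC(=O)C[C@H]2OO1
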